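**Retrosynthetic overview**
- The aryl ester C(=O)–OAr bond is made last, by acylating only the phenol of a phenol/tertiary-alcohol diol with (S)-3-acetoxybutanoic acid; the one stereocentre is bought with (S)-3-hydroxybutanoic acid.
- The strategy rests on the 1,3,4-trisubstituted benzene ring: acrylate on C1, the E-alkenyl chain on C3 and oxygen on C4 (oxygen para, alkenyl meta to the acrylate). Arene C1, C2, C5 and C6 come from C5, C6, C3 and C4 of a 5-substituted 2-pyrone, arene C3 and C4 from the two carbons of a siloxyalkyne, and pyrone O1–C2(=O) leaves as CO2.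
- The pyrone comes from coumalic acid by bromodecarboxylation and a Heck reaction with methyl acrylate.
- The siloxyalkyne comes from 2-methylbut-3-yn-2-ol by TES protection, hydrozirconation–iodination, Sonogashira ethynylation, C-desilylation, and acetylide oxygenation with O-silylation.
- The benzene ring is the only ring and is formed in step 8; desilylation and esterification follow.

Key step: step 8

Remark: (S)-3-hydroxybutanoic acid is taken as purchased enantiopure; its stereocentre is the only one in the target and no bond to it is made or broken in the route.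

**Step 1**
Reactants: 1 coumalic acid
Product: 2 5-bromo-2H-pyran-2-one
Conditions: NBS (1.05 equiv), LiOAc, MeCN–H2O, rt
Reagents that add atoms: N-bromosuccinimide, O=C1CCC(=O)N1Br
Why: Hunsdiecker-type ipso-bromodecarboxylation; C5 is the nucleophilic β-carbon of the ring enol ether, so Br+ adds there and the carboxylate leaves as CO2, while one equivalent of NBS should leave C3 unbrominated.

**Step 2**
Reactants: 2 5-bromo-2H-pyran-2-one; 3 methyl acrylate
Product: 4 methyl (E)-3-(2-oxo-2H-pyran-5-yl)acrylate
Conditions: Pd2(dba)3 (cat.), [HP(t-Bu)3]BF4 (cat.), Cy2NMe, 1,4-dioxane, 40 °C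
Reagents that add atoms: none
Why: Mizoroki–Heck reaction; zerovalent palladium inserts into the C5–Br bond, syn carbopalladation of the acrylate and syn β-hydride elimination give the E alkene, and the hindered amine and low temperature should spare the lactone and avoid thermal cycloaddition of the pyrone with methyl acrylate.

**Step 3**
Reactants: 5 2-methylbut-3-yn-2-ol
Product: 6 triethyl[(2-methylbut-3-yn-2-yl)oxy]silane
Conditions: TESOTf, 2,6-lutidine, CH2Cl2, 0 °C
Reagents that add atoms: triethylsilyl triflate, CC[Si](CC)(CC)OS(=O)(=O)C(F)(F)F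
Why: Silylation of a tertiary alcohol with a silyl triflate; the TES ether masks the hydroxyl during the organometallic steps that follow.

**Step 4**
Reactants: 6 triethyl[(2-methylbut-3-yn-2-yl)oxy]silane
Product: 8 (E)-triethyl[(4-iodo-2-methylbut-3-en-2-yl)oxy]silane, via alkenylzirconocene chloride 7 (not isolated)
Conditions: Cp2Zr(H)Cl, THF, rt; then I2, 0 °C
Reagents that add atoms: iodine, II
Why: Schwartz hydrozirconation adds Zr–H syn with zirconium on the terminal carbon (steric control by the quaternary centre), and iodinolysis of the C–Zr bond with retention should give only the E vinyl iodide.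

**Step 5**
Reactants: 8 (E)-triethyl[(4-iodo-2-methylbut-3-en-2-yl)oxy]silane; 9 ethynyltrimethylsilane
Product: 10 (E)-triethyl{[2-methyl-6-(trimethylsilyl)hex-3-en-5-yn-2-yl]oxy}silane
Conditions: PdCl2(PPh3)2 (cat.), CuI (cat.), Et3N, THF, rt
Reagents that add atoms: none
Why: Sonogashira coupling of a vinyl iodide at room temperature, which proceeds with retention of the E geometry.

**Step 6**
Reactants: 10 (E)-triethyl{[2-methyl-6-(trimethylsilyl)hex-3-en-5-yn-2-yl]oxy}silane
Product: 11 (E)-triethyl[(2-methylhex-3-en-5-yn-2-yl)oxy]silane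
Conditions: K2CO3 (cat.), MeOH, rt
Reagents that add atoms: none
Why: Methanolysis of the alkynyl C–Si bond by catalytic methoxide; the hindered tertiary TES ether is cleaved far more slowly under these conditions.

**Step 7**
Reactants: 11 (E)-triethyl[(2-methylhex-3-en-5-yn-2-yl)oxy]silane
Product: 14 (E)-2-methyl-2-(triethylsilyloxy)-6-(triisopropylsilyloxy)hex-3-en-5-yne, via lithium acetylide 12 (not isolated), via lithium ynolate 13 (not isolated)
Conditions: n-BuLi, THF, −78 °C; LiOOt-Bu (from t-BuOOH and LiN(SiMe3)2), −78 to 0 °C; TIPSOTf, −78 to 0 °C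
Reagents that add atoms: tert-butyl hydroperoxide, CC(C)(C)OO; triisopropylsilyl triflate, CC(C)[Si](C(C)C)(C(C)C)OS(=O)(=O)C(F)(F)F
Why: Electrophilic oxygenation of the lithium acetylide by lithium tert-butyl peroxide gives the lithium ynolate, which the bulky silyl triflate should trap on oxygen rather than on carbon to give an isolable triisopropylsilyl ynol ether.

**Step 8**
Reactants: 4 methyl (E)-3-(2-oxo-2H-pyran-5-yl)acrylate; 14 (E)-2-methyl-2-(triethylsilyloxy)-6-(triisopropylsilyloxy)hex-3-en-5-yne
Product: 16 methyl (E)-3-[3-((E)-3-methyl-3-(triethylsilyloxy)but-1-enyl)-4-(triisopropylsilyloxy)phenyl]acrylate, via bridged lactone 15 (not isolated)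
Conditions: 14 (1.5 equiv), degassed toluene, 100 °C, sealed tube
Reagents that add atoms: none
Why: The siloxyalkyne is a donor-polarised 2π component (nucleophilic at the carbon carrying the alkenyl chain) and the pyrone an electron-poor, s-cis-locked diene, so they should combine in an inverse-electron-demand Diels–Alder reaction, asynchronous with the bond from the alkenyl-bearing alkyne carbon to pyrone C6 leading and the bond from the oxygen-bearing carbon to pyrone C3 following, to give the 2-oxabicyclo[2.2.2]octadienone 15. The closest known reaction type is the benzannulation of coumalate-type 2-pyrones with ynol ethers, siloxyalkynes and ynamines. The benzene ring is closed by this intermolecular [4+2] cycloaddition followed by retro-[4+2] extrusion of CO2 from 15, so that pyrone C3–C6 and the two alkyne carbons end up in the arene. No stereocentre remains, because the two bridgehead centres of 15 are erased on aromatisation and both E alkenes are untouched. The step needs regioselectivity (oxygen para and alkenyl chain meta to the acrylate), which is secured because C6 is the vinylogous Michael terminus of both the lactone and the acrylate whereas C3 is not electrophilic, and chemoselectivity for the ring diene over the acrylate alkene and over the exocyclic C6=C5–CH=CH diene, which is secured by the locked s-cis geometry, by irreversible CO2 loss and by leaving out silver salts and acids that turn siloxyalkynes toward [2+2] addition. The triisopropylsilyl group slows the 1,3-shift of silicon from oxygen to carbon (silylketene formation) at the reaction temperature.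

**Step 9**
Reactants: 16 methyl (E)-3-[3-((E)-3-methyl-3-(triethylsilyloxy)but-1-enyl)-4-(triisopropylsilyloxy)phenyl]acrylate
Product: 17 methyl (E)-3-[4-hydroxy-3-((E)-3-hydroxy-3-methylbut-1-enyl)phenyl]acrylate
Conditions: Bu4NF, AcOH, THF, 0 °C to rt
Reagents that add atoms: none
Why: Fluoride cleaves both Si–O bonds, and the acetic acid buffer keeps the medium near neutral so that the methyl ester is not hydrolysed and the o-hydroxystyryl tertiary carbinol does not ionise toward a 2,2-dimethylchromene.

**Step 10**
Reactants: 18 (S)-3-hydroxybutanoic acid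
Product: 19 (S)-3-acetoxybutanoic acid
Conditions: AcCl (excess), 0 °C to rt; evaporation, aqueous work-up
Reagents that add atoms: acetyl chloride, CC(=O)Cl
Why: O-acetylation of the secondary alcohol by the acid chloride; no bond to C3 is broken, so the S configuration of the purchased acid is carried through.

**Step 11**
Reactants: 17 methyl (E)-3-[4-hydroxy-3-((E)-3-hydroxy-3-methylbut-1-enyl)phenyl]acrylate; 19 (S)-3-acetoxybutanoic acid
Product: 20 methyl (E)-3-[4-{[(S)-3-acetoxybutanoyl]oxy}-3-((E)-3-hydroxy-3-methylbut-1-enyl)phenyl]acrylate (CNP0325017.1)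
Conditions: DCC (1.1 equiv), DMAP (cat.), CH2Cl2, 0 °C
Reagents that add atoms: none
Why: Steglich esterification; the acylpyridinium acylates the acidic, unhindered phenol much faster than the hindered tertiary allylic alcohol, and the stereocentre β to the carbonyl is not epimerisable under these conditions.

**Compound list**
1 | coumalic acid (2-oxo-2H-pyran-5-carboxylic acid) | O=C(O)C1=COC(=O)C=C1 | starting material
2 | 5-bromo-2H-pyran-2-one | O=C1C=CC(Br)=CO1 | intermediate
3 | methyl acrylate | C=CC(=O)OC | starting material
4 | methyl (E)-3-(2-oxo-2H-pyran-5-yl)acrylate | COC(=O)/C=C/C1=COC(=O)C=C1 | intermediate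
5 | 2-methylbut-3-yn-2-ol | CC(C)(O)C#C | starting material
6 | triethyl[(2-methylbut-3-yn-2-yl)oxy]silane | CC(C)(O[Si](CC)(CC)CC)C#C | intermediate
7 | chlorobis(cyclopentadienyl)[(E)-3-methyl-3-(triethylsilyloxy)but-1-enyl]zirconium (alkenylzirconocene chloride) | CC(C)(O[Si](CC)(CC)CC)/C=C/[Zr](Cl)(C1C=CC=C1)C1C=CC=C1 | intermediate
8 | (E)-triethyl[(4-iodo-2-methylbut-3-en-2-yl)oxy]silane | CC(C)(O[Si](CC)(CC)CC)/C=C/I | intermediate
9 | ethynyltrimethylsilane | C#C[Si](C)(C)C | starting material
10 | (E)-triethyl{[2-methyl-6-(trimethylsilyl)hex-3-en-5-yn-2-yl]oxy}silane | CC(C)(O[Si](CC)(CC)CC)/C=C/C#C[Si](C)(C)C | intermediate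
11 | (E)-triethyl[(2-methylhex-3-en-5-yn-2-yl)oxy]silane | CC(C)(O[Si](CC)(CC)CC)/C=C/C#C | intermediate
12 | lithium acetylide of 11 | CC(C)(O[Si](CC)(CC)CC)/C=C/C#C[Li] | intermediate
13 | lithium (E)-5-methyl-5-(triethylsilyloxy)hex-3-en-1-yn-1-olate (lithium ynolate) | CC(C)(O[Si](CC)(CC)CC)/C=C/C#CO[Li] | intermediate
14 | (E)-2-methyl-2-(triethylsilyloxy)-6-(triisopropylsilyloxy)hex-3-en-5-yne | CC(C)(O[Si](CC)(CC)CC)/C=C/C#CO[Si](C(C)C)(C(C)C)C(C)C | intermediate
15 | bridged lactone: racemic 2-oxabicyclo[2.2.2]octa-5,7-dien-3-one with the (E)-acrylate on C6, the (E)-3-methyl-3-(triethylsilyloxy)but-1-enyl chain on C7 and OTIPS on C8 | COC(=O)/C=C/C1=CC2C(=O)OC1C(/C=C/C(C)(C)O[Si](CC)(CC)CC)=C2O[Si](C(C)C)(C(C)C)C(C)C | intermediate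
16 | methyl (E)-3-[3-((E)-3-methyl-3-(triethylsilyloxy)but-1-enyl)-4-(triisopropylsilyloxy)phenyl]acrylate | COC(=O)/C=C/c1ccc(O[Si](C(C)C)(C(C)C)C(C)C)c(/C=C/C(C)(C)O[Si](CC)(CC)CC)c1 | intermediate
17 | methyl (E)-3-[4-hydroxy-3-((E)-3-hydroxy-3-methylbut-1-enyl)phenyl]acrylate | COC(=O)/C=C/c1ccc(O)c(/C=C/C(C)(C)O)c1 | intermediate
18 | (S)-3-hydroxybutanoic acid | C[C@H](O)CC(=O)O | starting material
19 | (S)-3-acetoxybutanoic acid | C[C@H](OC(C)=O)CC(=O)O | intermediate
20 | methyl (E)-3-[4-{[(S)-3-acetoxybutanoyl]oxy}-3-((E)-3-hydroxy-3-methylbut-1-enyl)phenyl]acrylate | COC(=O)/C=C/c1ccc(OC(=O)C[C@H](C)OC(C)=O)c(/C=C/C(C)(C)O)c1 | target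

Total step count: 11.
Longest linear sequence: 8 steps (steps 3, 4, 5, 6, 7, 8, 9 and 11, from 2-methylbut-3-yn-2-ol).

**Steps most likely to fail**

Step 8. The acrylate-substituted pyrone is a weaker acceptor than a coumalate, so the temperature needed may allow silicon migration from oxygen to carbon in the siloxyalkyne before cycloaddition. Addition may also occur across the exocyclic diene (ring C5=C6 with the acrylate alkene), and the acrylate may oligomerise. The fallback sets out from 14 and uses commercial methyl coumalate, the classical more electron-poor diene, in toluene at 60–80 °C. This should pass through the bridged lactone F1 and, after CO2 loss, give methyl 3-[(E)-3-methyl-3-(triethylsilyloxy)but-1-enyl]-4-(triisopropylsilyloxy)benzoate F2. Reduction with i-Bu2AlH (CH2Cl2, −78 °C) should give the benzyl alcohol F3, oxidation with MnO2 (CH2Cl2, rt) the benzaldehyde F4, and an E-selective Wittig reaction with Ph3P=CHCO2Me (toluene, 60 °C) rejoins the route at 16.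

Step 7. Oxygen transfer to the conjugated enyne acetylide may be incomplete, the ynolate may be silylated on carbon, or the siloxyalkyne may hydrolyse or rearrange during isolation. The fallback sets out from 8. Carbonylation (Pd(OAc)2, PPh3, CO 1 atm, MeOH, Et3N, DMF, 50 °C) should give methyl (E)-4-methyl-4-(triethylsilyloxy)pent-2-enoate F5. A Kowalski ester homologation sequence follows: LiCHBr2 from CH2Br2 and lithium 2,2,6,6-tetramethylpiperidide (THF, −78 °C), then LiN(SiMe3)2, then n-BuLi (−78 °C to rt). It passes through the lithium enolate of (E)-1,1-dibromo-5-methyl-5-(triethylsilyloxy)hex-3-en-2-one F6, whose bromine–lithium exchange and rearrangement deliver the ynolate. The fallback thereby rejoins the route at 13, which is silylated with TIPSOTf to 14 as in step 7.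

Step 2. The pyrone ring may be opened by base during the coupling, the pyrone may undergo thermal cycloaddition with methyl acrylate, or oxidative addition at C5 may be slow. The fallback sets out from 2 and replaces the Heck reaction by a base-free Stille coupling (Pd(PPh3)4, CuI, DMF, 50 °C) with methyl (E)-3-(tributylstannyl)acrylate F7. F7 would be made by radical hydrostannation of methyl propiolate (Bu3SnH, AIBN, 70 °C) with chromatographic separation of the E isomer. The coupling rejoins the route at 4.

**Further compounds**
F1 | step 8 | bridged lactone: racemic methyl 3-oxo-2-oxabicyclo[2.2.2]octa-5,7-diene-6-carboxylate with the (E)-3-methyl-3-(triethylsilyloxy)but-1-enyl chain on C7 and OTIPS on C8 | COC(=O)C1=CC2C(=O)OC1C(/C=C/C(C)(C)O[Si](CC)(CC)CC)=C2O[Si](C(C)C)(C(C)C)C(C)C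
F2 | step 8 | methyl 3-[(E)-3-methyl-3-(triethylsilyloxy)but-1-enyl]-4-(triisopropylsilyloxy)benzoate | COC(=O)c1ccc(O[Si](C(C)C)(C(C)C)C(C)C)c(/C=C/C(C)(C)O[Si](CC)(CC)CC)c1
F3 | step 8 | {3-[(E)-3-methyl-3-(triethylsilyloxy)but-1-enyl]-4-(triisopropylsilyloxy)phenyl}methanol | OCc1ccc(O[Si](C(C)C)(C(C)C)C(C)C)c(/C=C/C(C)(C)O[Si](CC)(CC)CC)c1
F4 | step 8 | 3-[(E)-3-methyl-3-(triethylsilyloxy)but-1-enyl]-4-(triisopropylsilyloxy)benzaldehyde | O=Cc1ccc(O[Si](C(C)C)(C(C)C)C(C)C)c(/C=C/C(C)(C)O[Si](CC)(CC)CC)c1
F5 | step 7 | methyl (E)-4-methyl-4-(triethylsilyloxy)pent-2-enoate | COC(=O)/C=C/C(C)(C)O[Si](CC)(CC)CC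
F6 | step 7 | lithium enolate of (E)-1,1-dibromo-5-methyl-5-(triethylsilyloxy)hex-3-en-2-one | [Li]OC(=C(Br)Br)/C=C/C(C)(C)O[Si](CC)(CC)CC
F7 | step 2 | methyl (E)-3-(tributylstannyl)acrylate | CCCC[Sn](CCCC)(CCCC)/C=C/C(=O)OC
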